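**Plan**
- Numbering used: dioxane ring O1–C2(aryl)–C3(C9H2OH)–O4 fused to ring B, OMe on C5, side chain on C7; ring A is the 3,4-dihydroxy-5-methoxyphenyl group. In this frame the target is cis-(2S,3R) with an E alkene.
- Cuts: the side-chain C=C (Wittig, then ester to alcohol); O4–C3 (phenoxide opens a C3–C9 oxirane); O1–C2 (Mitsunobu ether); the oxirane oxygen and the C2–vinyl bond (epoxidation, Grignard). Both arenes come from 5-hydroxyvanillin.
- Enabling feature: C3 carries O4 (the oxygen ortho to the C5 methoxy) and a free C9 hydroxymethyl group and is not benzylic. This is the footprint of an SN2 attack of phenol O4 on the internal carbon of a terminal C3–C9 epoxide, which closes the 1,4-dioxane ring.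
- Forward order: ring A aldehyde, vinyl carbinol, anti epoxy alcohol; ring B phenol attached at C2; O4 unmasked; dioxane ring closed (the only ring made); debenzylation; two-carbon homologation; reduction.
- Stereochemistry: the kinetic resolution fixes C3 (S) and C2 (R) in the epoxy alcohol; the Mitsunobu reaction inverts C2 to S; the ring closure inverts C3 to R, hence cis. The stabilised ylide gives the E alkene.

Key step: step 7

Step 1
Reactants: 1 5-hydroxyvanillin; 2 benzyl bromide
Product: 4 3,4-bis(benzyloxy)-5-methoxybenzaldehyde, via 4-O-benzyl monoether 3 (not isolated)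
Conditions: BnBr (2.4 equiv), K2CO3, DMF, 60 °C
Reagents that add atoms: benzyl bromide (2), BrCc1ccccc1
Why: Williamson ether synthesis on both phenols; the 4-OH, acidified by the para-formyl group, is alkylated first and the 3-OH follows with excess bromide, and no stereocentre is involved.

Step 2
Reactants: 4 3,4-bis(benzyloxy)-5-methoxybenzaldehyde; 5 vinylmagnesium bromide
Product: 7 rac-1-[3,4-bis(benzyloxy)-5-methoxyphenyl]prop-2-en-1-ol, via bromomagnesium alkoxide 6 (not isolated)
Conditions: CH2=CHMgBr, THF, −78 → 0 °C; then H2O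
Reagents that add atoms: vinylmagnesium bromide (5), C=C[Mg]Br
Why: Grignard addition to a non-enolisable aryl aldehyde gives the secondary allylic alcohol as a racemate (the new centre C2 is resolved in step 3), and the benzyl ethers are inert.

Step 3
Reactants: 7 rac-1-[3,4-bis(benzyloxy)-5-methoxyphenyl]prop-2-en-1-ol
Product: 8 (R)-[3,4-bis(benzyloxy)-5-methoxyphenyl][(S)-oxiran-2-yl]methanol (anti, erythro)
Conditions: Ti(OiPr)4 (0.2 equiv), D-(−)-DIPT (0.3 equiv), t-BuOOH (0.5 equiv), 4 Å MS, CH2Cl2, −20 °C
Reagents that add atoms: tert-butyl hydroperoxide, CC(C)(C)OO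
Why: Sharpless kinetic resolution of a secondary allylic alcohol: with the D-(−)-tartrate the (S)-alkenol should be epoxidised much faster and with anti (erythro) oxygen delivery, so C3 (S) is set by the catalyst and C2 (R in the product, same spatial arrangement as in the (S)-alkenol) by selection of one enantiomer, while the limiting peroxide leaves the (R)-alkenol untouched.

Step 4
Reactants: 1 5-hydroxyvanillin; 9 allyl bromide
Product: 10 4-(allyloxy)-3-hydroxy-5-methoxybenzaldehyde
Conditions: allyl bromide (1.05 equiv), NaHCO3, DMF, 40 °C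
Reagents that add atoms: allyl bromide (9), C=CCBr
Why: Regioselective Williamson mono-alkylation: hydrogencarbonate ionises only the most acidic 4-OH (para to the formyl group), so the 3-OH that becomes O1 stays free.

Step 5
Reactants: 8 (R)-[3,4-bis(benzyloxy)-5-methoxyphenyl][(S)-oxiran-2-yl]methanol; 10 4-(allyloxy)-3-hydroxy-5-methoxybenzaldehyde
Product: 11 4-(allyloxy)-3-{(S)-[3,4-bis(benzyloxy)-5-methoxyphenyl][(S)-oxiran-2-yl]methoxy}-5-methoxybenzaldehyde
Conditions: PPh3, DIAD, THF, 0 °C → rt
Reagents that add atoms: none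
Why: Mitsunobu etherification: the phenol displaces the alkoxyphosphonium group by SN2 and forms O1–C2 with inversion (R to S), while the adjacent oxirane and the out-of-plane para-benzyloxy group (flanked on both sides) disfavour ionisation at C2, and the epoxide is stable under these neutral conditions.

Step 6
Reactants: 11 4-(allyloxy)-3-{(S)-[3,4-bis(benzyloxy)-5-methoxyphenyl][(S)-oxiran-2-yl]methoxy}-5-methoxybenzaldehyde
Product: 12 3-{(S)-[3,4-bis(benzyloxy)-5-methoxyphenyl][(S)-oxiran-2-yl]methoxy}-4-hydroxy-5-methoxybenzaldehyde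
Conditions: Pd(PPh3)4 (5 mol %), PhNHMe, THF, rt
Reagents that add atoms: none
Why: Tsuji–Trost deallylation: zerovalent palladium ionises the aryl allyl ether (the formyl-stabilised phenoxide is a good leaving group) and N-methylaniline captures the allyl unit; this scavenger is too weakly basic to deprotonate the phenol or open the oxirane, so 12 should be isolated uncyclised.

Step 7
Reactants: 12 3-{(S)-[3,4-bis(benzyloxy)-5-methoxyphenyl][(S)-oxiran-2-yl]methoxy}-4-hydroxy-5-methoxybenzaldehyde
Product: 14 (2S,3R)-2-[3,4-bis(benzyloxy)-5-methoxyphenyl]-3-(hydroxymethyl)-5-methoxy-2,3-dihydro-1,4-benzodioxine-7-carbaldehyde, via potassium phenoxide 13 (not isolated)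
Conditions: K2CO3 (1.5 equiv), DMF, 50 °C
Reagents that add atoms: none
Why: Carbonate converts the phenol O4–H (acidified by the para-formyl group) into phenoxide 13, which attacks the internal oxirane carbon C3 from the side opposite the C3–O bond, so O4–C3 forms with inversion and the oxirane oxygen leaves on C9 as the alkoxide that becomes the free hydroxymethyl group after proton transfer from hydrogencarbonate. The closest known reaction is the closure of 2-(oxiranylmethoxy)phenoxides to 2-hydroxymethyl-1,4-benzodioxanes in catechol/epichlorohydrin chemistry. The dioxane ring closes in the 6-exo-tet mode, the breaking C3–O bond lying outside the new ring. C3 becomes R by SN2 inversion of the (S)-oxirane carbon, and with C2 (S) fixed in step 5 the aryl and CH2OH groups end up cis, a relation dictated by the substrate and not by ring thermodynamics. The step needs attack at C3 (6-exo) instead of C9 (7-endo, benzodioxepine) and no ionisation at C2: the shorter tether and the collinear approach favour the six-membered transition state, C3 is not benzylic and reacts by pure SN2, and the mild carbonate together with the benzyl-capped ring A phenols prevents quinone-methide opening of the C2–O1 ether.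

Step 8
Reactants: 14 (2S,3R)-2-[3,4-bis(benzyloxy)-5-methoxyphenyl]-3-(hydroxymethyl)-5-methoxy-2,3-dihydro-1,4-benzodioxine-7-carbaldehyde
Product: 15 (2S,3R)-2-(3,4-dihydroxy-5-methoxyphenyl)-3-(hydroxymethyl)-5-methoxy-2,3-dihydro-1,4-benzodioxine-7-carbaldehyde
Conditions: H2 (1 atm), 10% Pd/C, EtOAc, rt, stopped at full debenzylation
Reagents that add atoms: none
Why: Hydrogenolysis of aryl benzyl ethers over palladium should be faster than reduction of the aryl aldehyde or cleavage of the cyclic secondary C2–O1 ether in neutral ethyl acetate; it is placed here because no alkene is present yet, and C2 and C3 are untouched.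

Step 9
Reactants: 15 (2S,3R)-2-(3,4-dihydroxy-5-methoxyphenyl)-3-(hydroxymethyl)-5-methoxy-2,3-dihydro-1,4-benzodioxine-7-carbaldehyde; 16 methyl (triphenylphosphoranylidene)acetate
Product: 17 methyl (E)-3-[(2S,3R)-2-(3,4-dihydroxy-5-methoxyphenyl)-3-(hydroxymethyl)-5-methoxy-2,3-dihydro-1,4-benzodioxin-7-yl]prop-2-enoate
Conditions: Ph3P=CHCO2Me (1.5 equiv), THF, 40 °C, argon
Reagents that add atoms: methyl (triphenylphosphoranylidene)acetate (16), COC(=O)C=P(c1ccccc1)(c1ccccc1)c1ccccc1
Why: Wittig olefination with a stabilised ylide gives the (E)-enoate; the ylide is too weak a base to generate much ring A phenoxide, so the p-hydroxybenzyl ether at C2 should not open through a quinone methide.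

Step 10
Reactants: 17 methyl (E)-3-[(2S,3R)-2-(3,4-dihydroxy-5-methoxyphenyl)-3-(hydroxymethyl)-5-methoxy-2,3-dihydro-1,4-benzodioxin-7-yl]prop-2-enoate
Product: 19 (E)-3-[(2S,3R)-2-(3,4-dihydroxy-5-methoxyphenyl)-3-(hydroxymethyl)-5-methoxy-2,3-dihydro-1,4-benzodioxin-7-yl]prop-2-en-1-ol, via enal 18 (not isolated)
Conditions: iBu2AlH (7 equiv), THF, −78 → 0 °C; then aq. potassium sodium tartrate
Reagents that add atoms: none
Why: DIBAL-H 1,2-reduction of the enoate through the enal to the allylic alcohol without conjugate reduction; the excess hydride covers the three acidic OH groups, and the low temperature with a neutral tartrate work-up should preserve the cis-dioxane and the E alkene.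

**Compound list**
1 | 5-hydroxyvanillin (3,4-dihydroxy-5-methoxybenzaldehyde) | COc1cc(C=O)cc(O)c1O | starting material
2 | benzyl bromide | BrCc1ccccc1 | starting material
3 | 4-(benzyloxy)-3-hydroxy-5-methoxybenzaldehyde (formed in the flask) | COc1cc(C=O)cc(O)c1OCc1ccccc1 | intermediate
4 | 3,4-bis(benzyloxy)-5-methoxybenzaldehyde | COc1cc(C=O)cc(OCc2ccccc2)c1OCc1ccccc1 | intermediate
5 | vinylmagnesium bromide | C=C[Mg]Br | starting material
6 | bromomagnesium alkoxide of 7 (racemic, formed in the flask) | C=CC(O[Mg]Br)c1cc(OC)c(OCc2ccccc2)c(OCc2ccccc2)c1 | intermediate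
7 | rac-1-[3,4-bis(benzyloxy)-5-methoxyphenyl]prop-2-en-1-ol | C=CC(O)c1cc(OC)c(OCc2ccccc2)c(OCc2ccccc2)c1 | intermediate
8 | (R)-[3,4-bis(benzyloxy)-5-methoxyphenyl][(S)-oxiran-2-yl]methanol | COc1cc([C@@H](O)[C@@H]2CO2)cc(OCc3ccccc3)c1OCc4ccccc4 | intermediate
9 | allyl bromide | C=CCBr | starting material
10 | 4-(allyloxy)-3-hydroxy-5-methoxybenzaldehyde | COc1cc(C=O)cc(O)c1OCC=C | intermediate
11 | 4-(allyloxy)-3-{(S)-[3,4-bis(benzyloxy)-5-methoxyphenyl][(S)-oxiran-2-yl]methoxy}-5-methoxybenzaldehyde | COc1cc([C@H](Oc2cc(C=O)cc(OC)c2OCC=C)[C@@H]2CO2)cc(OCc3ccccc3)c1OCc4ccccc4 | intermediate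
12 | 3-{(S)-[3,4-bis(benzyloxy)-5-methoxyphenyl][(S)-oxiran-2-yl]methoxy}-4-hydroxy-5-methoxybenzaldehyde | COc1cc([C@H](Oc2cc(C=O)cc(OC)c2O)[C@@H]2CO2)cc(OCc3ccccc3)c1OCc4ccccc4 | intermediate
13 | potassium phenoxide of 12 (formed in the flask) | COc1cc([C@H](Oc2cc(C=O)cc(OC)c2[O-])[C@@H]2CO2)cc(OCc3ccccc3)c1OCc4ccccc4.[K+] | intermediate
14 | (2S,3R)-2-[3,4-bis(benzyloxy)-5-methoxyphenyl]-3-(hydroxymethyl)-5-methoxy-2,3-dihydro-1,4-benzodioxine-7-carbaldehyde | COc1cc([C@@H]2Oc3cc(C=O)cc(OC)c3O[C@@H]2CO)cc(OCc4ccccc4)c1OCc5ccccc5 | intermediate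
15 | (2S,3R)-2-(3,4-dihydroxy-5-methoxyphenyl)-3-(hydroxymethyl)-5-methoxy-2,3-dihydro-1,4-benzodioxine-7-carbaldehyde | COc1cc([C@@H]2Oc3cc(C=O)cc(OC)c3O[C@@H]2CO)cc(O)c1O | intermediate
16 | methyl (triphenylphosphoranylidene)acetate | COC(=O)C=P(c1ccccc1)(c1ccccc1)c1ccccc1 | starting material
17 | methyl (E)-3-[(2S,3R)-2-(3,4-dihydroxy-5-methoxyphenyl)-3-(hydroxymethyl)-5-methoxy-2,3-dihydro-1,4-benzodioxin-7-yl]prop-2-enoate | COc1cc([C@@H]2Oc3cc(/C=C/C(=O)OC)cc(OC)c3O[C@@H]2CO)cc(O)c1O | intermediate
18 | (E)-3-[(2S,3R)-2-(3,4-dihydroxy-5-methoxyphenyl)-3-(hydroxymethyl)-5-methoxy-2,3-dihydro-1,4-benzodioxin-7-yl]prop-2-enal (formed in the flask) | COc1cc([C@@H]2Oc3cc(/C=C/C=O)cc(OC)c3O[C@@H]2CO)cc(O)c1O | intermediate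
19 | (E)-3-[(2S,3R)-2-(3,4-dihydroxy-5-methoxyphenyl)-3-(hydroxymethyl)-5-methoxy-2,3-dihydro-1,4-benzodioxin-7-yl]prop-2-en-1-ol (CNP0174261.1) | COc1cc([C@@H]2Oc3cc(/C=C/CO)cc(OC)c3O[C@@H]2CO)cc(O)c1O | target

**Step count**
Total: 10 steps. Longest linear sequence: 9 steps from 5-hydroxyvanillin (steps 1, 2, 3, 5, 6, 7, 8, 9, 10); step 4 is a one-step branch.

**Steps most likely to fail**

Step 7. The phenoxide may attack the terminal carbon C9 (7-endo closure to the seven-membered benzodioxepine). It may also react so slowly, because the formyl group lowers its nucleophilicity, that intermolecular opening competes. The fallback sets out from 11 and makes only C3 available for ring closure. Acid-catalysed hydration of the oxirane at C9 (cat. HClO4, THF/H2O; the C3–O bond is not touched) gives the diol F1. TBSCl and imidazole silylate the primary hydroxyl to give the silyl ether F2. Pd(PPh3)4 with PhNHMe frees O4 to give the phenol F3. An intramolecular Mitsunobu reaction (PPh3, DIAD, THF) can then activate only the C3 hydroxyl and closes O4–C3 with the same inversion, giving the silylated benzodioxane F4. Buffered fluoride (Bu4NF, AcOH, THF) removes the silyl group and the route is rejoined at 14.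

Step 5. Partial ionisation of the activated benzylic alcohol would erode the inversion at C2, so that the separable C2 epimer of 11 forms alongside it. The hindered carbinol may also react slowly enough for the reduced azodicarboxylate to compete as the nucleophile. The fallback sets out from 8 and separates activation from displacement. MsCl and Et3N in CH2Cl2 at −20 °C give the mesylate F5 with retention. The caesium phenoxide of 10 (Cs2CO3, DMF, 0 °C) then displaces the sulfonate directly with inversion, as phenoxides do with oxiranylmethyl sulfonates, and the route is rejoined at 11.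

Step 8. Over-reduction of the formyl group, or hydrogenolysis of the benzylic C2–O1 bond, may accompany the debenzylation. The fallback sets out from 14 and avoids hydrogen altogether. The Wittig reaction with 16 is run first and gives the bis-benzyl enoate F6. The two benzyl ethers are then cleaved with BCl3 and pentamethylbenzene (CH2Cl2, −78 °C), which spares the alkene and the ester, and the route is rejoined at 17.

**Further compounds**
F1 | step 7 | 4-(allyloxy)-3-{(1S,2S)-1-[3,4-bis(benzyloxy)-5-methoxyphenyl]-2,3-dihydroxypropoxy}-5-methoxybenzaldehyde | COc1cc([C@H](Oc2cc(C=O)cc(OC)c2OCC=C)[C@@H](O)CO)cc(OCc3ccccc3)c1OCc4ccccc4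
F2 | step 7 | 4-(allyloxy)-3-{(1S,2S)-1-[3,4-bis(benzyloxy)-5-methoxyphenyl]-3-[(tert-butyldimethylsilyl)oxy]-2-hydroxypropoxy}-5-methoxybenzaldehyde | COc1cc([C@H](Oc2cc(C=O)cc(OC)c2OCC=C)[C@@H](O)CO[Si](C)(C)C(C)(C)C)cc(OCc3ccccc3)c1OCc4ccccc4
F3 | step 7 | 3-{(1S,2S)-1-[3,4-bis(benzyloxy)-5-methoxyphenyl]-3-[(tert-butyldimethylsilyl)oxy]-2-hydroxypropoxy}-4-hydroxy-5-methoxybenzaldehyde | COc1cc([C@H](Oc2cc(C=O)cc(OC)c2O)[C@@H](O)CO[Si](C)(C)C(C)(C)C)cc(OCc3ccccc3)c1OCc4ccccc4
F4 | step 7 | (2S,3R)-2-[3,4-bis(benzyloxy)-5-methoxyphenyl]-3-{[(tert-butyldimethylsilyl)oxy]methyl}-5-methoxy-2,3-dihydro-1,4-benzodioxine-7-carbaldehyde | COc1cc([C@@H]2Oc3cc(C=O)cc(OC)c3O[C@@H]2CO[Si](C)(C)C(C)(C)C)cc(OCc4ccccc4)c1OCc5ccccc5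
F5 | step 5 | (R)-[3,4-bis(benzyloxy)-5-methoxyphenyl][(S)-oxiran-2-yl]methyl methanesulfonate | COc1cc([C@@H](OS(C)(=O)=O)[C@@H]2CO2)cc(OCc3ccccc3)c1OCc4ccccc4
F6 | step 8 | methyl (E)-3-{(2S,3R)-2-[3,4-bis(benzyloxy)-5-methoxyphenyl]-3-(hydroxymethyl)-5-methoxy-2,3-dihydro-1,4-benzodioxin-7-yl}prop-2-enoate | COc1cc([C@@H]2Oc3cc(/C=C/C(=O)OC)cc(OC)c3O[C@@H]2CO)cc(OCc4ccccc4)c1OCc5ccccc5
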